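The synthesis rests on cutting ring B at C6–C7. An iodomethyl ketone (C7–C8), attached through C9 to a finished ring A, is turned into an α-keto radical. This radical adds 6-endo to C6, the terminus of an exocyclic methylene on C5, and the tertiary C5 radical then takes up hydrogen. One operation closes ring B, forms C6–C7 and sets C5. The step exploits the position of C5 between the quaternary carbons C4 and C10. They rule out 5-exo attack, and their syn-axial methyls C19 and C20 cover one face, so hydrogen arrives from the other and rings A/B become trans-fused. The precursor comes from an Ireland–Claisen union (C9–C10) of a carvone-derived ring A allylic alcohol with the complete side-chain acid.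

Key step: step 16

Remark on the chemistry: labdane numbering is used for every intermediate (ring A = C1–C5 and C10; C18 = CH2O and C19 = CH3 on C4; C20 = CH3 on C10). The target SMILES is read as the ent-labdane (2S,3S,4S,5S,9R,10S) with a 13Z alkene, an equatorial C18 hydroxymethyl group and a trans-diequatorial 2,3-dioxygenation.

Step 1
Reactants: 1 (R)-(−)-carvone
Product: 2 (5R)-6-methylcarvone (C6 epimer mixture)
Conditions: LiN(i-Pr)2, THF, −78 °C; MeI, −78 → 0 °C
Reagents that add atoms: iodomethane (CI)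
Why: Kinetic α′-enolate alkylation of the cross-conjugated enone brings in C19, and the new centre does not matter because it is re-enolised in the next step.

Step 2
Reactants: 2 (5R)-6-methylcarvone
Product: 4 (5S,6R)-2,6-dimethyl-5-(prop-1-en-2-yl)-6-[(triethylsilyloxy)methyl]cyclohex-2-en-1-one, via lithium aldolate 3 (not isolated)
Conditions: LiN(i-Pr)2, THF, −78 °C; monomeric CH2O in THF, −78 °C; Et3SiCl, −78 → 0 °C
Reagents that add atoms: formaldehyde (C=O); chlorotriethylsilane (CC[Si](Cl)(CC)CC)
Why: In this aldol hydroxymethylation the tetrasubstituted α′-enolate should take formaldehyde on the face opposite the pseudoaxial isopropenyl group at C3, which sets quaternary C4 with C18 trans and C19 cis to the C3 substituent, and silylation of the aldolate in the flask blocks retro-aldol loss of formaldehyde.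

Step 3
Reactants: 4 the silylated hydroxymethyl enone
Product: 6 ring A enol triflate [C5(OTf)=C10(CH3); isopropenyl on C3; CH3 plus CH2OSiEt3 on C4], via lithium enolate 5 (not isolated)
Conditions: LiBH(s-Bu)3, THF, −78 °C; N-(5-chloropyridin-2-yl)bis(trifluoromethanesulfonimide), −78 → 0 °C
Reagents that add atoms: N-(5-chloropyridin-2-yl)bis(trifluoromethanesulfonimide) (O=S(=O)(N(c1ccc(Cl)cn1)S(=O)(=O)C(F)(F)F)C(F)(F)F)
Why: Conjugate hydride reduction of an enone that carries hydrogen on its β-carbon gives the C5(O)=C10 enolate regiospecifically, and O-sulfonylation traps it as the tetrasubstituted enol triflate with C20 already in place and C3/C4 untouched.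

Step 4
Reactants: 6 ring A enol triflate
Product: 9 C3 acetate of the enol triflate (acetoxy in place of isopropenyl; same face), via methoxy hydroperoxide 7 (not isolated), via peracetate 8 (not isolated)
Conditions: O3, CH2Cl2–MeOH, −78 °C (dye end point); then Ac2O, Et3N, DMAP, CH2Cl2, 0 → 40 °C
Reagents that add atoms: ozone ([O-][O+]=O); methanol (CO)
Why: Ozonolysis in methanol followed by Criegee rearrangement of the acylated α-methoxy hydroperoxide lets C3 migrate from carbon to oxygen with retention, so the carvone centre becomes the C3–O centre, while the electron-poor and hindered triflate alkene should be spared.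

Step 5
Reactants: 9 acetoxy enol triflate
Product: 10 methyl ester [C5(CO2Me)=C10(CH3); C3 OAc; C18 OSiEt3]
Conditions: Pd(OAc)2 (10 mol %), PPh3, CO (1 atm), MeOH, Et3N, DMF, 60 °C
Reagents that add atoms: carbon monoxide ([C-]#[O+]); methanol (CO)
Why: Palladium-catalysed methoxycarbonylation of enol triflates works on 2,6,6-trisubstituted cyclohexenyl systems, installs C6 and affects no stereocentre.

Step 6
Reactants: 10 acetoxy methyl ester
Product: 11 (3R,4S)-3,6-diol with C18 OSiEt3
Conditions: i-Bu2AlH (excess), CH2Cl2, −78 → 0 °C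
Reagents that add atoms: none
Why: This hydride reduction of esters takes the enoate to the primary allylic alcohol without 1,4-reduction and cleaves the hindered C3 acetate in the same operation, so no base-mediated deacylation is needed.

Step 7
Reactants: 11 3,6-diol
Product: 13 (3R,4S) ring A allylic alcohol with trans-fused 3,18-acetonide, via triol 12 (not isolated)
Conditions: PPTS (cat.), MeOH, 25 °C; then 2,2-dimethoxypropane, acetone, 25 °C
Reagents that add atoms: 2,2-dimethoxypropane (COC(C)(C)OC)
Why: In this acid-catalysed transketalisation the labile primary triethylsilyl ether is methanolysed and the 3,18-diol closes the six-membered trans-fused dioxane under thermodynamic control, in preference to a seven-membered ketal with the C6 hydroxyl, which locks C19 axial and C18 equatorial.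

Step 8
Reactants: 14 2-butyne-1,4-diol
Product: 16 (E)-2-iodobut-2-ene-1,4-diol, via vinylstannane 15 (not isolated)
Conditions: Bu3SnH, PdCl2(PPh3)2 (2 mol %), THF, 25 °C; then I2, CH2Cl2, 0 °C
Reagents that add atoms: iodine (II)
Why: Palladium-catalysed hydrostannation is a syn addition and iododestannylation proceeds with retention, so hydrogen and iodine end up cis and the two CH2OH groups end up cis, as the 13Z alkene requires.

Step 9
Reactants: 16 (E)-2-iodobut-2-ene-1,4-diol
Product: 17 (E)-1,4-bis(tert-butyldiphenylsilyloxy)-2-iodobut-2-ene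
Conditions: TBDPSCl (2.2 equiv), imidazole, DMF, 25 °C
Reagents that add atoms: tert-butylchlorodiphenylsilane (CC(C)(C)[Si](Cl)(c1ccccc1)c1ccccc1)
Why: In this standard silylation tert-butyldiphenylsilyl ethers are chosen because they must outlast the aqueous acid that later removes the acetonide, which primary allylic tert-butyldimethylsilyl ethers would not, and because their bulk screens the C13=C14 alkene in the radical step.

Step 10
Reactants: 18 ethyl 4-bromobutanoate; 17 the alkenyl iodide
Product: 20 ethyl (Z)-7-(TBDPS-oxy)-5-[(TBDPS-oxy)methyl]hept-5-enoate, via alkylzinc bromide 19 (not isolated)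
Conditions: activated Zn, LiCl, THF, 50 °C; then 17, Pd(PPh3)4 (5 mol %), THF, 50 °C
Reagents that add atoms: none
Why: Negishi coupling of an ester-bearing alkylzinc bromide with an alkenyl iodide forms C12–C13 with retention of the alkene geometry.

Step 11
Reactants: 20 the ethyl ester
Product: 21 (Z)-7-(TBDPS-oxy)-5-[(TBDPS-oxy)methyl]hept-5-enoic acid (C8, C9, C11–C16)
Conditions: LiOH, THF–MeOH–H2O, 25 °C; then 1 M HCl to pH 4, 0 °C
Reagents that add atoms: lithium hydroxide ([Li+].[OH-])
Why: Saponification of an unhindered ethyl ester leaves the silyl ethers and the alkene untouched.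

Step 12
Reactants: 13 ring A allylic alcohol; 21 side-chain acid
Product: 22 allylic ester (C6–O–C8)
Conditions: DCC, DMAP (cat.), CH2Cl2, 25 °C
Reagents that add atoms: none
Why: Steglich esterification of a primary allylic alcohol joins the two fragments under neutral conditions and creates no stereocentre.

Step 13
Reactants: 22 allylic ester
Product: 25 (3R,4S,9S,10S) acid with C10 quaternary plus C5=C6H2 exocyclic methylene, via silyl ketene acetal 23 (not isolated), via trimethylsilyl ester 24 (not isolated)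
Conditions: LiN(i-Pr)2, THF–DMPU (4:1), −78 °C; Me3SiCl; −78 → 25 °C, then 65 °C; aqueous work-up
Reagents that add atoms: none
Why: In this Ireland–Claisen rearrangement deprotonation in THF–DMPU gives the Z(O)-enolate and hence the (Z)-silyl ketene acetal, which should rearrange through a chair with C11 and C1 equatorial on the ring A face opposite the axial C19 methyl held by the trans-fused acetonide, so that C10 (C20 axial, syn to C19) and C9 are set together while the C5 exocyclic methylene is unveiled.

Step 14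
Reactants: 25 the acid
Product: 26 methyl ketone (C7H3–C8(=O)–C9)
Conditions: MeLi (3.5 equiv), Et2O–THF, 0 → 25 °C; inverse quench into cold aq. NH4Cl
Reagents that add atoms: methyllithium ([Li]C)
Why: Organolithium addition to the lithium carboxylate gives a dilithio gem-diolate that collapses to the ketone only on work-up, which adds C7 in one step without over-addition and tolerates the ketal, silyl ethers and alkenes.

Step 15
Reactants: 26 methyl ketone
Product: 28 iodomethyl ketone [C7H2I–C8(=O)–C9H(C11–C16 chain)–C10; C5=C6H2; 3,18-acetonide; (3R,4S,9S,10S); 13Z], via silyl enol ether 27 (not isolated)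
Conditions: LiN(SiMe3)2, Me3SiCl, THF, −78 °C; then N-iodosuccinimide, THF, −78 → 0 °C, dark
Reagents that add atoms: N-iodosuccinimide (O=C1CCC(=O)N1I)
Why: Kinetic enolisation should occur only at the methyl group because C9–H is buried next to quaternary C10, and electrophilic iodination of the silyl enol ether is much faster than any reaction of N-iodosuccinimide with the two unactivated alkenes.

Step 16
Reactants: 28 iodomethyl ketone
Product: 29 trans-fused 17-nor-ent-labd-13Z-en-8-one 3,18-acetonide 15,16-bis-TBDPS ether; (3R,4S,5S,9S,10R)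
Conditions: (Me3Si)3SiH (1.5 equiv, syringe pump, 8 h), Et3B (0.2 equiv in portions), trace air, PhMe (5 mM), 25 °C
Reagents that add atoms: none
Why: Et3B and oxygen start a silyl-radical chain in which (Me3Si)3Si• removes iodine from 28 to give the electrophilic C7 radical next to the C8 carbonyl, this radical bonds to the electron-rich terminal C6 of the C5 methylene, and the tertiary C5 radical then abstracts hydrogen from the silane. The closest known reaction type is the reductive 6-endo cyclisation of α-carbonyl (2-oxohex-5-enyl) radicals onto 1,1-disubstituted alkenes. Ring B closes in the 6-endo-trig mode through a chair with the C9 side chain equatorial, because the 5-exo alternative would have to bond to C5 between two quaternary carbons and would twist the radical out of conjugation with the carbonyl. The single new stereocentre, C5, is controlled by the syn-axial methyls C19 and C20, which close one face so that the bulky silane delivers hydrogen axially from the other and a trans-decalin results. The step needs cyclisation to outrun direct reduction, a 1,5-hydrogen shift from allylic C12 and 6-exo or 7-endo capture by C13=C14; high dilution with slow silane addition, the fully substituted C10 in the tether, and the two bulky, inductively deactivating CH2OTBDPS groups on that alkene should secure this, and prematurely reduced material is simply 26, which can be re-iodinated. Et3B is kept substoichiometric because α-keto radicals are also intercepted by it as boron enolates.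

Step 17
Reactants: 29 C8 decalone
Product: 30 8(17)-methylene compound; (3R,4S,5S,9R,10S)
Conditions: Ph3PCH3Br, KOt-Bu, THF, 0 → 65 °C
Reagents that add atoms: methyltriphenylphosphonium bromide (C[P+](c1ccccc1)(c1ccccc1)c1ccccc1.[Br-])
Why: Wittig methylenation is the standard route to the exocyclic alkene from 8-oxolabdanes, and the basic medium cannot damage C9 because the equatorial side chain is already the more stable arrangement.

Step 18
Reactants: 30 acetonide
Product: 31 3,18-diol
Conditions: AcOH–H2O–THF (3:1:1), 40 °C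
Reagents that add atoms: none
Why: Mild acid hydrolysis of the isopropylidene ketal should leave the acid-stable tert-butyldiphenylsilyl ethers and the exocyclic methylene intact.

Step 19
Reactants: 31 3,18-diol
Product: 32 18-O-TBS ether with free C3 hydroxyl
Conditions: TBSCl (1.1 equiv), imidazole, CH2Cl2, 0 → 25 °C
Reagents that add atoms: tert-butylchlorodimethylsilane (CC(C)(C)[Si](C)(C)Cl)
Why: Chemoselective silylation favours the primary C18 hydroxyl over the secondary C3 hydroxyl that flanks quaternary C4.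

Step 20
Reactants: 32 C3 alcohol
Product: 33 C3 ketone
Conditions: Dess–Martin periodinane, CH2Cl2, 25 °C
Reagents that add atoms: none
Why: Dess–Martin oxidation converts the hindered secondary alcohol under near-neutral conditions without touching the alkenes or silyl ethers, and C4 cannot epimerise or undergo retro-aldol cleavage because it is quaternary and C18 is protected.

Step 21
Reactants: 33 C3 ketone
Product: 34 (2S)-2-hydroxy-3-ketone (equatorial hydroxyl)
Conditions: KN(SiMe3)2, THF, −78 °C; 2-(phenylsulfonyl)-3-phenyloxaziridine, −78 °C; AcOH quench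
Reagents that add atoms: 2-(phenylsulfonyl)-3-phenyloxaziridine (O=S(=O)(c1ccccc1)N1OC1c1ccccc1)
Why: In this enolate hydroxylation with an N-sulfonyloxaziridine the ketone can enolise only toward C2, the oxidant should approach from the face opposite the axial C19 and C20 methyls to give the equatorial C2 alcohol as in 4,4-dimethyl-3-ketoterpenoids, and the reagent does not epoxidise the alkenes.

Step 22
Reactants: 34 α-hydroxy ketone
Product: 35 2-O-TBS ether
Conditions: TBSOTf, 2,6-lutidine, CH2Cl2, −78 → 0 °C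
Reagents that add atoms: tert-butyldimethylsilyl triflate (CC(C)(C)[Si](C)(C)OS(=O)(=O)C(F)(F)F)
Why: Silylation with a silyl triflate and a hindered pyridine base masks O2 before C3 is reduced, so that only O3 is free for acylation later.

Step 23
Reactants: 35 2-silyloxy-3-ketone
Product: 36 (2S,3S)-3-alcohol (equatorial hydroxyl)
Conditions: NaBH4, MeOH–THF, −20 °C
Reagents that add atoms: none
Why: In this borohydride reduction hydride should enter axially from the face free of the C19 methyl and give the equatorial C3 alcohol trans to O2, as with 4,4-disubstituted 3-ketoterpenoids, and the low temperature suppresses 1,2-silyl migration.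

Step 24
Reactants: 36 C3 alcohol; 37 angelic acid
Product: 39 fully silylated 3-angelate, via mixed anhydride 38 (not isolated)
Conditions: 37, 2,4,6-Cl3C6H2COCl, Et3N, PhMe, 25 °C; then 36, 80 °C (no DMAP)
Reagents that add atoms: none
Why: Yamaguchi-type mixed-anhydride acylation without a nucleophilic amine catalyst avoids the reversible conjugate addition that turns angelate into tiglate, so the Z geometry of 37 should be carried into the ester.

Step 25
Reactants: 39 tetrasilyl ether
Product: 40 target; 2,15,16,18-tetrahydroxy-ent-labda-8(17),13Z-dien-3-yl angelate; (2S,3S,4S,5S,9R,10S)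
Conditions: HF·pyridine, pyridine–THF, 0 → 25 °C
Reagents that add atoms: none
Why: Fluoride-mediated global desilylation in a weakly acidic medium frees all four hydroxyls without the base-induced migration of the angelate to O2 or O18 and without isomerising either alkene.

Compound list
1 | (R)-(−)-carvone | CC1=CC[C@@H](C(C)=C)CC1=O | starting material
2 | (5R)-6-methylcarvone, C6 epimer mixture | CC1=CC[C@@H](C(C)=C)C(C)C1=O | intermediate
3 | lithium aldolate of the C4 hydroxymethylation | [Li+].CC1=CC[C@@H](C(C)=C)[C@](C)(C[O-])C1=O | intermediate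
4 | (5S,6R)-2,6-dimethyl-5-(prop-1-en-2-yl)-6-[(triethylsilyloxy)methyl]cyclohex-2-en-1-one (CH2OSiEt3 trans to isopropenyl) | CC1=CC[C@@H](C(C)=C)[C@](C)(CO[Si](CC)(CC)CC)C1=O | intermediate
5 | lithium C5(O)=C10 enolate | [Li+].CC1=C([O-])[C@@](C)(CO[Si](CC)(CC)CC)[C@H](C(C)=C)CC1 | intermediate
6 | ring A enol triflate, C3 isopropenyl | CC1=C(OS(=O)(=O)C(F)(F)F)[C@@](C)(CO[Si](CC)(CC)CC)[C@H](C(C)=C)CC1 | intermediate
7 | α-methoxy hydroperoxide on C3 (epimers at the peroxy carbon) | CC1=C(OS(=O)(=O)C(F)(F)F)[C@@](C)(CO[Si](CC)(CC)CC)[C@H](C(C)(OC)OO)CC1 | intermediate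
8 | peracetate of 7 | CC1=C(OS(=O)(=O)C(F)(F)F)[C@@](C)(CO[Si](CC)(CC)CC)[C@H](C(C)(OC)OOC(C)=O)CC1 | intermediate
9 | ring A enol triflate, C3 acetate | CC1=C(OS(=O)(=O)C(F)(F)F)[C@@](C)(CO[Si](CC)(CC)CC)[C@H](OC(C)=O)CC1 | intermediate
10 | ring A methyl enoate, C3 acetate | CC1=C(C(=O)OC)[C@@](C)(CO[Si](CC)(CC)CC)[C@H](OC(C)=O)CC1 | intermediate
11 | (3R,4S) ring A 3,6-diol, C18 OSiEt3 | CC1=C(CO)[C@@](C)(CO[Si](CC)(CC)CC)[C@H](O)CC1 | intermediate
12 | (3R,4S) ring A 3,6,18-triol | CC1=C(CO)[C@@](C)(CO)[C@H](O)CC1 | intermediate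
13 | (3R,4S) ring A allylic alcohol, trans-fused 3,18-acetonide | CC1=C(CO)[C@@]2(C)COC(C)(C)O[C@@H]2CC1 | intermediate
14 | 2-butyne-1,4-diol | OCC#CCO | starting material
15 | (E)-2-(tributylstannyl)but-2-ene-1,4-diol | CCCC[Sn](CCCC)(CCCC)/C(=C/CO)CO | intermediate
16 | (E)-2-iodobut-2-ene-1,4-diol | I/C(=C/CO)CO | intermediate
17 | (E)-1,4-bis(tert-butyldiphenylsilyloxy)-2-iodobut-2-ene | I/C(=C/CO[Si](c1ccccc1)(c1ccccc1)C(C)(C)C)CO[Si](c1ccccc1)(c1ccccc1)C(C)(C)C | intermediate
18 | ethyl 4-bromobutanoate | CCOC(=O)CCCBr | starting material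
19 | (4-ethoxy-4-oxobutyl)zinc bromide | CCOC(=O)CCC[Zn]Br | intermediate
20 | ethyl (Z)-7-(TBDPS-oxy)-5-[(TBDPS-oxy)methyl]hept-5-enoate | CCOC(=O)CCC/C(=C/CO[Si](c1ccccc1)(c1ccccc1)C(C)(C)C)CO[Si](c1ccccc1)(c1ccccc1)C(C)(C)C | intermediate
21 | (Z)-7-(TBDPS-oxy)-5-[(TBDPS-oxy)methyl]hept-5-enoic acid | OC(=O)CCC/C(=C/CO[Si](c1ccccc1)(c1ccccc1)C(C)(C)C)CO[Si](c1ccccc1)(c1ccccc1)C(C)(C)C | intermediate
22 | allylic ester of 13 with 21 | CC1=C(COC(=O)CCC/C(=C/CO[Si](c4ccccc4)(c4ccccc4)C(C)(C)C)CO[Si](c4ccccc4)(c4ccccc4)C(C)(C)C)[C@@]2(C)COC(C)(C)O[C@@H]2CC1 | intermediate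
23 | (Z)-trimethylsilyl ketene acetal of 22 (OSiMe3 cis to C11) | CC1=C(CO/C(O[Si](C)(C)C)=C/CC/C(=C/CO[Si](c4ccccc4)(c4ccccc4)C(C)(C)C)CO[Si](c4ccccc4)(c4ccccc4)C(C)(C)C)[C@@]2(C)COC(C)(C)O[C@@H]2CC1 | intermediate
24 | trimethylsilyl ester of 25 | C[Si](C)(C)OC(=O)[C@@H](CC/C(=C/CO[Si](c1ccccc1)(c1ccccc1)C(C)(C)C)CO[Si](c1ccccc1)(c1ccccc1)C(C)(C)C)[C@]1(C)CC[C@H]2OC(C)(C)OC[C@]2(C)C1=C | intermediate
25 | (3R,4S,9S,10S) C8 acid, C5 exocyclic methylene | OC(=O)[C@@H](CC/C(=C/CO[Si](c1ccccc1)(c1ccccc1)C(C)(C)C)CO[Si](c1ccccc1)(c1ccccc1)C(C)(C)C)[C@]1(C)CC[C@H]2OC(C)(C)OC[C@]2(C)C1=C | intermediate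
26 | methyl ketone (C7H3–C8=O) | CC(=O)[C@@H](CC/C(=C/CO[Si](c1ccccc1)(c1ccccc1)C(C)(C)C)CO[Si](c1ccccc1)(c1ccccc1)C(C)(C)C)[C@]1(C)CC[C@H]2OC(C)(C)OC[C@]2(C)C1=C | intermediate
27 | C7=C8 trimethylsilyl enol ether | C=C(O[Si](C)(C)C)[C@@H](CC/C(=C/CO[Si](c1ccccc1)(c1ccccc1)C(C)(C)C)CO[Si](c1ccccc1)(c1ccccc1)C(C)(C)C)[C@]1(C)CC[C@H]2OC(C)(C)OC[C@]2(C)C1=C | intermediate
28 | iodomethyl ketone, key-step precursor, (3R,4S,9S,10S), 13Z | ICC(=O)[C@@H](CC/C(=C/CO[Si](c1ccccc1)(c1ccccc1)C(C)(C)C)CO[Si](c1ccccc1)(c1ccccc1)C(C)(C)C)[C@]1(C)CC[C@H]2OC(C)(C)OC[C@]2(C)C1=C | intermediate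
29 | trans-fused C8 decalone 3,18-acetonide, key-step product, (3R,4S,5S,9S,10R) | O=C1CC[C@H]2[C@@](C)(CC[C@H]3OC(C)(C)OC[C@]23C)[C@@H]1CC/C(=C/CO[Si](c1ccccc1)(c1ccccc1)C(C)(C)C)CO[Si](c1ccccc1)(c1ccccc1)C(C)(C)C | intermediate
30 | 8(17)-methylene 3,18-acetonide | C=C1CC[C@H]2[C@@](C)(CC[C@H]3OC(C)(C)OC[C@]23C)[C@@H]1CC/C(=C/CO[Si](c1ccccc1)(c1ccccc1)C(C)(C)C)CO[Si](c1ccccc1)(c1ccccc1)C(C)(C)C | intermediate
31 | 3,18-diol | C=C1CC[C@H]2[C@@](C)(CC[C@@H](O)[C@]2(C)CO)[C@@H]1CC/C(=C/CO[Si](c1ccccc1)(c1ccccc1)C(C)(C)C)CO[Si](c1ccccc1)(c1ccccc1)C(C)(C)C | intermediate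
32 | 18-O-TBS 3-alcohol | C=C1CC[C@H]2[C@@](C)(CC[C@@H](O)[C@]2(C)CO[Si](C)(C)C(C)(C)C)[C@@H]1CC/C(=C/CO[Si](c1ccccc1)(c1ccccc1)C(C)(C)C)CO[Si](c1ccccc1)(c1ccccc1)C(C)(C)C | intermediate
33 | C3 ketone | C=C1CC[C@H]2[C@@](C)(CCC(=O)[C@]2(C)CO[Si](C)(C)C(C)(C)C)[C@@H]1CC/C(=C/CO[Si](c1ccccc1)(c1ccccc1)C(C)(C)C)CO[Si](c1ccccc1)(c1ccccc1)C(C)(C)C | intermediate
34 | (2S)-2-hydroxy-3-ketone | C=C1CC[C@H]2[C@@](C)(C[C@H](O)C(=O)[C@]2(C)CO[Si](C)(C)C(C)(C)C)[C@@H]1CC/C(=C/CO[Si](c1ccccc1)(c1ccccc1)C(C)(C)C)CO[Si](c1ccccc1)(c1ccccc1)C(C)(C)C | intermediate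
35 | 2-O-TBS-3-ketone | C=C1CC[C@H]2[C@@](C)(C[C@H](O[Si](C)(C)C(C)(C)C)C(=O)[C@]2(C)CO[Si](C)(C)C(C)(C)C)[C@@H]1CC/C(=C/CO[Si](c1ccccc1)(c1ccccc1)C(C)(C)C)CO[Si](c1ccccc1)(c1ccccc1)C(C)(C)C | intermediate
36 | (2S,3S)-2-O-TBS-3-alcohol | C=C1CC[C@H]2[C@@](C)(C[C@H](O[Si](C)(C)C(C)(C)C)[C@@H](O)[C@]2(C)CO[Si](C)(C)C(C)(C)C)[C@@H]1CC/C(=C/CO[Si](c1ccccc1)(c1ccccc1)C(C)(C)C)CO[Si](c1ccccc1)(c1ccccc1)C(C)(C)C | intermediate
37 | angelic acid, (Z)-2-methylbut-2-enoic acid | C/C=C(/C)C(=O)O | starting material
38 | angelic 2,4,6-trichlorobenzoic anhydride | C/C=C(/C)C(=O)OC(=O)c1c(Cl)cc(Cl)cc1Cl | intermediate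
39 | tetrasilylated 3-angelate | C=C1CC[C@H]2[C@@](C)(C[C@H](O[Si](C)(C)C(C)(C)C)[C@@H](OC(=O)/C(C)=C\C)[C@]2(C)CO[Si](C)(C)C(C)(C)C)[C@@H]1CC/C(=C/CO[Si](c1ccccc1)(c1ccccc1)C(C)(C)C)CO[Si](c1ccccc1)(c1ccccc1)C(C)(C)C | intermediate
40 | CNP0324138.1, 2,15,16,18-tetrahydroxy-ent-labda-8(17),13Z-dien-3-yl angelate | C=C1CC[C@H]2[C@@](C)(C[C@H](O)[C@@H](OC(=O)/C(C)=C\C)[C@]2(C)CO)[C@@H]1CC/C(=C/CO)CO | target

Total step count: 25. Longest linear sequence: 21 steps (steps 1–7 and 12–25, from 1). The side-chain acid takes 4 steps (8–11).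

Steps most likely to fail

Step 16. Several things can go wrong here:
- Hydrogen transfer to the C7 radical may come before ring closure.
- A 1,5-hydrogen shift from allylic C12 may intervene.
- The side-chain alkene may capture the radical.
- Facial control may leak when C5 takes up hydrogen.

The fallback forms the same C6–C7 bond by polar chemistry and sets out from 26. Hydroboration with 9-BBN-H (THF, 65 °C; then NaBO3·4H2O) places boron on terminal C6 and hydrogen on C5 from the face away from C19 and C20. It also reduces C8, giving the 6,8-diol F1. Dess–Martin oxidation gives the keto aldehyde F2, in which C5 can still equilibrate toward the equatorial formyl group. Piperidinium acetate in hot benzene effects the only feasible intramolecular aldol condensation (C7 onto C6), giving the Δ6-en-8-one F3. Conjugate reduction with [(Ph3P)CuH]6 returns to the route at 29.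

Step 13. Leakage in ketene acetal geometry or in the chair/boat preference would scramble C9, and the slow rearrangement at the tetrasubstituted alkene makes this worse. The fallback replaces kinetic control of C9 by thermodynamic control and sets out from 22. The rearrangement is run for conversion only, and the C9-epimeric acid F4 formed beside 25 is not separated. It is carried through the operations of steps 14–16 as the 9-epi methyl ketone F5, the 9-epi iodomethyl ketone F6 and the 9-epi decalone F7. In the decalone C9 is α to the C8 carbonyl, so DBU in warm toluene should equilibrate the axial side chain to the equatorial one. All material then converges on 29.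

Step 24. Acylation of the very hindered C3 hydroxyl may be sluggish, and Z-to-E isomerisation of the angeloyl unit may occur under forcing. The fallback builds the alkene on an ester that is already in place and sets out from 36. DCC/DMAP acylation with 2-[bis(2,2,2-trifluoroethoxy)phosphoryl]propanoic acid, a saturated acid that can be forced without geometric risk, gives the phosphonopropionate F8. Still–Gennari olefination (KN(SiMe3)2, 18-crown-6, THF, −78 °C; acetaldehyde) then forms the Z-trisubstituted enoate and returns to the route at 39.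

Further compounds
F1 | step 16 | 6,8-diol from hydroboration and ketone reduction (C8 epimers; H5 as in 29) | CC(O)[C@@H](CC/C(=C/CO[Si](c1ccccc1)(c1ccccc1)C(C)(C)C)CO[Si](c1ccccc1)(c1ccccc1)C(C)(C)C)[C@]1(C)CC[C@H]2OC(C)(C)OC[C@]2(C)[C@H]1CO
F2 | step 16 | C6 aldehyde C8 methyl ketone | CC(=O)[C@@H](CC/C(=C/CO[Si](c1ccccc1)(c1ccccc1)C(C)(C)C)CO[Si](c1ccccc1)(c1ccccc1)C(C)(C)C)[C@]1(C)CC[C@H]2OC(C)(C)OC[C@]2(C)[C@H]1C=O
F3 | step 16 | Δ6-en-8-one | O=C1C=C[C@H]2[C@@](C)(CC[C@H]3OC(C)(C)OC[C@]23C)[C@@H]1CC/C(=C/CO[Si](c1ccccc1)(c1ccccc1)C(C)(C)C)CO[Si](c1ccccc1)(c1ccccc1)C(C)(C)C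
F4 | step 13 | 9-epi acid | OC(=O)[C@H](CC/C(=C/CO[Si](c1ccccc1)(c1ccccc1)C(C)(C)C)CO[Si](c1ccccc1)(c1ccccc1)C(C)(C)C)[C@]1(C)CC[C@H]2OC(C)(C)OC[C@]2(C)C1=C
F5 | step 13 | 9-epi methyl ketone | CC(=O)[C@H](CC/C(=C/CO[Si](c1ccccc1)(c1ccccc1)C(C)(C)C)CO[Si](c1ccccc1)(c1ccccc1)C(C)(C)C)[C@]1(C)CC[C@H]2OC(C)(C)OC[C@]2(C)C1=C
F6 | step 13 | 9-epi iodomethyl ketone | ICC(=O)[C@H](CC/C(=C/CO[Si](c1ccccc1)(c1ccccc1)C(C)(C)C)CO[Si](c1ccccc1)(c1ccccc1)C(C)(C)C)[C@]1(C)CC[C@H]2OC(C)(C)OC[C@]2(C)C1=C
F7 | step 13 | 9-epi decalone (axial side chain) | O=C1CC[C@H]2[C@@](C)(CC[C@H]3OC(C)(C)OC[C@]23C)[C@H]1CC/C(=C/CO[Si](c1ccccc1)(c1ccccc1)C(C)(C)C)CO[Si](c1ccccc1)(c1ccccc1)C(C)(C)C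
F8 | step 24 | 3-O-[2-(bis(2,2,2-trifluoroethoxy)phosphoryl)propanoyl] derivative of 36 | C=C1CC[C@H]2[C@@](C)(C[C@H](O[Si](C)(C)C(C)(C)C)[C@@H](OC(=O)C(C)P(=O)(OCC(F)(F)F)OCC(F)(F)F)[C@]2(C)CO[Si](C)(C)C(C)(C)C)[C@@H]1CC/C(=C/CO[Si](c1ccccc1)(c1ccccc1)C(C)(C)C)CO[Si](c1ccccc1)(c1ccccc1)C(C)(C)C
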